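**Remark on the chemistry (assumption):** the SMILES is read as (1R,5S,6R), with the C5 hydroxyl on the same face as the oxirane oxygen; 2,4-dibromoanisole and (2E,6E)-farnesyl bromide are taken as commercial; "farnesyl" below always means (2E,6E)-3,7,11-trimethyldodeca-2,6,10-trien-1-yl.

Ring atoms of every intermediate are called by the numbering of the target: C1 (quaternary oxirane carbon with the chain), C2 (ketone), C3 (vinyl CH), C4 (C–OCH3), C5 (carbinol), C6 (oxirane CH), O7 (oxirane oxygen). Compound names carry their own IUPAC locants.

## Analysis of the target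

Yanuthone X2 (13) is a cyclohexenone ring (C1–C6) cis-fused to an oxirane (C1, C6, O7). C2 is a ketone, C3=C4 bears the methoxy group at C4 (a vinylogous ester), C5 is a secondary carbinol, and the quaternary oxirane carbon C1 carries the farnesyl chain. The three stereocentres are contiguous, C1 (R), C6 (R) and C5 (S), and the C5 hydroxyl is syn to O7, so C5–C6–C1/O7 is a cis-2,3-epoxy alcohol. The sensitive groups are the three trisubstituted chain alkenes (peracids, halonium sources, strong acids), the oxirane next to a ketone, and the C5 hydrogen, whose removal by base would open the oxirane by vinylogous β-elimination. The ring is at the oxidation level of a hydroquinone plus one oxygen: any intermediate with a C1=C6 double bond, a hydrogen on C5 and a free C2 carbonyl is the keto tautomer of a phenol and aromatises. The hard points are the absolute configuration of the quaternary C1 on a flat ring, the oxidation of one double bond out of five, and the regiochemistry of the vinylogous ester (carbonyl next to the quaternary carbon). The feature that invites the strategy is the syn relation of the C5 oxygen and O7 across a C1=C6 bond that is allylic to C5: one carbinol set by a catalyst can deliver the oxygen to both C1 and C6 in one event.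

## Retrosynthetic reasoning

**13 back to 12.** The C4–OCH3 bond is cut first. The vinylogous ester is written as the product of an addition–elimination at the β-carbon of a β-iodo enone, so that C4 carries iodine through the oxidative part of the route. An enol ether at C3=C4 would be the most nucleophilic double bond of every earlier intermediate, whereas a vinyl iodide is the least. Forward, iodide has to be exchanged for the methoxy group on 12 without touching the oxirane.

**12 back to 11.** The C2 carbonyl is masked as its dimethyl ketal. The ketal removes the aromatisation pathway until the oxirane is in place. With iodine at C4 the unmasking is regiochemically unambiguous; with an alkoxy group there, the 1,3-dioxygenated allyl cation could be captured at either end. Forward, a mild hydrolysis of 11 has to leave oxirane and polyene alone.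

**11 back to 10 (key disconnection).** Both C–O bonds of the oxirane, C1–O7 and C6–O7, are cut. This leaves the cyclohexa-2,5-dienol 10 with a single stereocentre, C5. The C5 oxygen can carry the oxidant to the C1=C6 bond and to the correct face, so the quaternary C1 and C6 no longer need a chiral reagent. Forward, oxygen must be transferred to one of five double bonds, on one face, without ionising the ketal.

**10 back to 9.** The C5–H bond is cut; 9 is an achiral cross-conjugated dienone. Its two flanks differ by the iodine on the α-carbon C4, which is what an oxazaborolidine-catalysed reduction needs to tell the faces apart. This step sets the only stereocentre that comes from a catalyst.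

**9 back to 8.** The C4–I bond is cut. Forward, an α-iodination of the enone must choose the unsubstituted arm of the dienone (C3=C4) over the arm that bears the chain.

**8 back to 7.** One C2–OCH3 bond and the C5 carbonyl are traced back to a para-methoxyphenol. Oxidative dearomatisation in the alcohol of the ketal puts the ketal on the carbon next to the chain-bearing carbon, as the order of unmasking requires.

**7 back to 4, and 4 back to 1 and 2.** The phenolic C5–O bond is cut to an aryl bromide, and the C1–C1' bond between ring and chain is cut to an aryl nucleophile and the allylic bromide 2. Both bromines come from 1; they differ in their rate of metal–halogen exchange, so chain and oxygen enter in the right order without protecting groups.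

## Alternatives that were turned down

**Alternative 1:** the textbook disconnection. The oxirane C–O bonds are cut on the quinone monoketal A1 (2-farnesyl-4,4,5-trimethoxycyclohexa-2,5-dien-1-one), made in two steps from 3,4-dimethoxyphenol. The forward key step is an asymmetric Weitz–Scheffer epoxidation (tert-butyl hydroperoxide, chiral phase-transfer catalyst) to the epoxy ketal A2, followed by ketal hydrolysis and hydride reduction at C5 anti to the oxirane. It is the shortest route (five steps). It was turned down as the main line because its only stereo-determining event is an intermolecular conjugate addition of a peroxide anion to an α-branched, cross-conjugated dienone. The catalyst has no covalent or directing contact with the substrate and must distinguish two faces of an almost planar ring that differ only remotely. All three stereocentres then depend on a selectivity that the structure does not help, and the oily farnesyl intermediates offer no easy enrichment.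

**Alternative 2:** an enzymatic entry. An arene dioxygenase (toluene dioxygenase in whole cells) would convert bromobenzene into the cis-dihydrodiol A3, two oxygenated stereocentres in one step. It was turned down on mapping grounds.
- The two oxygens of A3 sit on adjacent sp3 carbons and both stay as C–O single bonds. In the target the cis pair is C5–OH/C6–O7, and O7 must also bond to C1; a carbon that already bears the diol oxygen cannot be part of the alkene that is epoxidised.
- The bromine-bearing sp2 carbon can take the chain by cross-coupling only while it is sp2, so the chain-bearing alkene would have to be epoxidised afterwards by an electrophilic oxidant in the presence of three more nucleophilic chain alkenes.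
- C2 and C4 would still have to be raised to the ketone level. The route would exceed twelve steps.

**Alternative 3:** dearomatisation at the chain-bearing carbon. Phenol A4 (2-farnesyl-5-methoxyphenol) would be hydroxylated at C1 with a pentavalent iodine reagent to the ortho-quinol A5, which fixes the C1–O bond first. Nucleophilic epoxidation of the distal C5=C6 bond and Payne rearrangement would then move the oxirane to C1/C6 and release the C5 hydroxyl. It was turned down for three reasons.
- The Payne step is an intramolecular SN2 opening: the C1 oxygen attacks C6 with inversion, so the C5–O bond ends anti to the new oxirane and the product is the C5 epimer A6.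
- Correcting it needs a Mitsunobu inversion or an oxidation/reduction pair.
- 6-Alkyl-6-hydroxycyclohexa-2,4-dienones such as A5 dimerise readily by [4+2] cycloaddition, and enantiocontrol in the hydroxylation of a simple 2-alkylphenol is weakly supported.

Key step: step 6

## Route

**Step 1**
Reactants: 1 2,4-dibromo-1-methoxybenzene; 2 (2E,6E)-farnesyl bromide
Product: 4 4-bromo-2-[(2E,6E)-farnesyl]-1-methoxybenzene, via aryllithium 3 (not isolated)
Conditions: n-BuLi (1.0 equiv), Et2O, −78 °C; then CuI (10 mol%), 2, −78 °C to rt
Reagents that add atoms: n-butyllithium, [Li]CCCC (lithium of 3 only)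
Why: Bromine–lithium exchange should occur at the bromine ortho to the methoxy group (chelation and inductive stabilisation of the aryllithium); copper-catalysed SN2 coupling with the primary allylic bromide then forms the C1–C1' bond with retention of the (2E,6E) geometry.

**Step 2**
Reactants: 4 4-bromo-2-[(2E,6E)-farnesyl]-1-methoxybenzene
Product: 7 3-[(2E,6E)-farnesyl]-4-methoxyphenol, via aryllithium 5 (not isolated), via lithium aryltrimethoxyborate 6 (not isolated)
Conditions: n-BuLi, THF, −78 °C; B(OMe)3, −78 °C to rt; 30% H2O2, 0 °C
Reagents that add atoms: hydrogen peroxide, OO (phenol oxygen); trimethyl borate, COB(OC)OC (boron and methoxy groups of 6 only); n-butyllithium, [Li]CCCC (lithium of 5 and 6 only)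
Why: A second bromine–lithium exchange, borylation and oxidative aryl migration from boron to oxygen (borate oxidation) turn the remaining C–Br bond into the phenol at C5; the basic peroxide is nucleophilic and should leave the trisubstituted alkenes untouched.

**Step 3**
Reactants: 7 3-[(2E,6E)-farnesyl]-4-methoxyphenol
Product: 8 3-[(2E,6E)-farnesyl]-4,4-dimethoxycyclohexa-2,5-dien-1-one
Conditions: PhI(OAc)2 (1.1 equiv), MeOH, 0 °C
Reagents that add atoms: methanol, CO
Why: Oxidative dearomatisation of a para-methoxyphenol (ligand exchange on trivalent iodine, then attack of methanol at the para carbon) should give the quinone monoketal; the phenol is oxidised far faster than isolated alkenes, and the ketal carbon is the future C2.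

**Step 4**
Reactants: 8 3-[(2E,6E)-farnesyl]-4,4-dimethoxycyclohexa-2,5-dien-1-one
Product: 9 5-[(2E,6E)-farnesyl]-2-iodo-4,4-dimethoxycyclohexa-2,5-dien-1-one
Conditions: I2 (1.5 equiv), pyridine/CH2Cl2 (1:1), 0 °C to rt
Reagents that add atoms: iodine, II
Why: Pyridine-mediated α-iodination of an enone (Johnson iodination): conjugate addition of pyridine, iodination of the enolate and elimination; pyridine should add only to the unsubstituted β-carbon C3 and not to the β-carbon that carries the chain, so iodine enters at C4.

**Step 5**
Reactants: 9 5-[(2E,6E)-farnesyl]-2-iodo-4,4-dimethoxycyclohexa-2,5-dien-1-one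
Product: 10 (1S)-5-[(2E,6E)-farnesyl]-2-iodo-4,4-dimethoxycyclohexa-2,5-dien-1-ol
Conditions: (3aR)-1-methyl-3,3-diphenyltetrahydro-1H,3H-pyrrolo[1,2-c][1,3,2]oxazaborole [(R)-Me-CBS] (20 mol%), catecholborane (1.5 equiv), toluene, −78 °C; MeOH quench, basic aqueous wash
Reagents that add atoms: none
Why: CBS reduction of an α-halo enone; the α-iodovinyl flank acts as the large group and the unsubstituted vinyl flank as the small one, so the (R)-configured catalyst should deliver hydride to the face that gives the (S)-carbinol at C5. Catecholborane at −78 °C does not hydroborate the chain alkenes.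

**Step 6**
Reactants: 10 (1S)-5-[(2E,6E)-farnesyl]-2-iodo-4,4-dimethoxycyclohexa-2,5-dien-1-ol
Product: 11 (1R,2S,6R)-6-[(2E,6E)-farnesyl]-3-iodo-5,5-dimethoxy-7-oxabicyclo[4.1.0]hept-3-en-2-ol
Conditions: VO(acac)2 (5 mol%), t-BuOOH (in decane, 1.3 equiv), toluene, 0 °C
Reagents that add atoms: tert-butyl hydroperoxide, CC(C)(C)OO
Why: Hydroxyl-directed epoxidation of a cyclic allylic alcohol; the closest known reaction type is the cis-selective VO(acac)2/t-BuOOH epoxidation of cyclohex-2-enols and the 2,3-selective epoxidation of geraniol. The carbinol of 10 exchanges onto the oxovanadium tert-butylperoxide to give a vanadate ester, and the bound peroxide oxygen is passed intramolecularly to the C1=C6 double bond. The oxirane (C1–O7–C6) is closed in one concerted, suprafacial oxygen transfer (a [2+1] addition through a spiro transition state), so both C–O bonds form on the same face. C6 and the quaternary C1 are set together by the C5 stereocentre: the tether allows delivery only to the face that carries the C5–O bond, which should give the cis-epoxy alcohol. The step needs chemoselectivity among five C=C bonds; the three chain alkenes are four or more atoms away from the carbinol carbon and cannot reach the metal-bound peroxide, and the other allylic alkene (C3=C4) is deactivated by iodine. It also needs the bis-allylic ketal to survive, for which low temperature, an apolar solvent and a catalytic amount of the weakly Lewis acidic vanadium ester are chosen; once the oxirane is in place the ring can no longer aromatise.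

**Step 7**
Reactants: 11 (1R,2S,6R)-6-[(2E,6E)-farnesyl]-3-iodo-5,5-dimethoxy-7-oxabicyclo[4.1.0]hept-3-en-2-ol
Product: 12 (1R,5S,6R)-1-[(2E,6E)-farnesyl]-5-hydroxy-4-iodo-7-oxabicyclo[4.1.0]hept-3-en-2-one
Conditions: pyridinium p-toluenesulfonate (20 mol%), acetone/H2O (10:1), rt
Reagents that add atoms: water, O
Why: Acid-catalysed hydrolysis of an allylic dimethyl ketal through the oxocarbenium ion unmasks the C2 ketone; the β-iodo enone should form with unambiguous regiochemistry because iodine, unlike an alkoxy group, offers no second site for ketone formation.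

**Step 8**
Reactants: 12 (1R,5S,6R)-1-[(2E,6E)-farnesyl]-5-hydroxy-4-iodo-7-oxabicyclo[4.1.0]hept-3-en-2-one
Product: 13 yanuthone X2, (1R,5S,6R)-1-[(2E,6E)-farnesyl]-5-hydroxy-4-methoxy-7-oxabicyclo[4.1.0]hept-3-en-2-one
Conditions: NaOMe (1.2 equiv), MeOH, −20 to 0 °C
Reagents that add atoms: sodium methoxide, [Na+].[O-]C
Why: Addition–elimination at the β-carbon of the β-iodo enone (a vinylogous acyl halide) should install the methoxy group at C4; no stereocentre is touched, and the C5 alkoxide, being syn to the oxirane, cannot undergo Payne rearrangement.

## Compound list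

1 | 2,4-dibromo-1-methoxybenzene (2,4-dibromoanisole) | COc1ccc(Br)cc1Br | starting material
2 | (2E,6E)-1-bromo-3,7,11-trimethyldodeca-2,6,10-triene (farnesyl bromide) | BrC/C=C(\C)CC/C=C(\C)CCC=C(C)C | starting material
3 | (5-bromo-2-methoxyphenyl)lithium | [Li]c1cc(Br)ccc1OC | intermediate (not isolated)
4 | 4-bromo-1-methoxy-2-[(2E,6E)-3,7,11-trimethyldodeca-2,6,10-trien-1-yl]benzene | COc1ccc(Br)cc1C/C=C(\C)CC/C=C(\C)CCC=C(C)C | intermediate
5 | {4-methoxy-3-[(2E,6E)-3,7,11-trimethyldodeca-2,6,10-trien-1-yl]phenyl}lithium | [Li]c1ccc(OC)c(C/C=C(\C)CC/C=C(\C)CCC=C(C)C)c1 | intermediate (not isolated)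
6 | lithium trimethoxy{4-methoxy-3-[(2E,6E)-3,7,11-trimethyldodeca-2,6,10-trien-1-yl]phenyl}borate | [Li+].CO[B-](OC)(OC)c1ccc(OC)c(C/C=C(\C)CC/C=C(\C)CCC=C(C)C)c1 | intermediate (not isolated)
7 | 4-methoxy-3-[(2E,6E)-3,7,11-trimethyldodeca-2,6,10-trien-1-yl]phenol | COc1ccc(O)cc1C/C=C(\C)CC/C=C(\C)CCC=C(C)C | intermediate
8 | 4,4-dimethoxy-3-[(2E,6E)-3,7,11-trimethyldodeca-2,6,10-trien-1-yl]cyclohexa-2,5-dien-1-one | COC1(OC)C=CC(=O)C=C1C/C=C(\C)CC/C=C(\C)CCC=C(C)C | intermediate
9 | 2-iodo-4,4-dimethoxy-5-[(2E,6E)-3,7,11-trimethyldodeca-2,6,10-trien-1-yl]cyclohexa-2,5-dien-1-one | COC1(OC)C=C(I)C(=O)C=C1C/C=C(\C)CC/C=C(\C)CCC=C(C)C | intermediate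
10 | (1S)-2-iodo-4,4-dimethoxy-5-[(2E,6E)-3,7,11-trimethyldodeca-2,6,10-trien-1-yl]cyclohexa-2,5-dien-1-ol | IC1=CC(OC)(OC)C(C/C=C(\C)CC/C=C(\C)CCC=C(C)C)=C[C@@H]1O | intermediate
11 | (1R,2S,6R)-3-iodo-5,5-dimethoxy-6-[(2E,6E)-3,7,11-trimethyldodeca-2,6,10-trien-1-yl]-7-oxabicyclo[4.1.0]hept-3-en-2-ol | IC1=CC(OC)(OC)[C@]2(C/C=C(\C)CC/C=C(\C)CCC=C(C)C)O[C@@H]2[C@@H]1O | intermediate
12 | (1R,5S,6R)-5-hydroxy-4-iodo-1-[(2E,6E)-3,7,11-trimethyldodeca-2,6,10-trien-1-yl]-7-oxabicyclo[4.1.0]hept-3-en-2-one | IC1=CC(=O)[C@]2(C/C=C(\C)CC/C=C(\C)CCC=C(C)C)O[C@@H]2[C@@H]1O | intermediate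
13 | yanuthone X2, (1R,5S,6R)-5-hydroxy-4-methoxy-1-[(2E,6E)-3,7,11-trimethyldodeca-2,6,10-trien-1-yl]-7-oxabicyclo[4.1.0]hept-3-en-2-one | COC1=CC(=O)[C@]2(C/C=C(\C)CC/C=C(\C)CCC=C(C)C)O[C@@H]2[C@@H]1O | target

## Step count and least certain steps

Total step count: 8. Longest linear sequence: 8 steps (from 1; 2 enters in step 1).

**Step 6 (key step).** The most likely failure is ionisation of the bis-allylic dimethyl ketal at the Lewis acidic vanadium centre, followed by loss of the C5 proton and aromatisation. Oxidation of the carbinol back to the dienone could also compete with oxygen transfer. The fallback gives up the relay from C5 and returns to nucleophilic epoxidation of a quinone. It sets out from farnesyl bromide 2 and comes back at 13. Commercial 1-bromo-2,4,5-trimethoxybenzene F1 would be lithiated (n-BuLi, Et2O, −78 °C) and coupled with 2 under CuI catalysis to give 1-farnesyl-2,4,5-trimethoxybenzene F2. Oxidative demethylation with (NH4)2Ce(NO3)6 in MeCN/H2O at 0 °C should give 2-farnesyl-5-methoxy-1,4-benzoquinone F3. Weitz–Scheffer epoxidation with t-BuOOH, catalytic aqueous NaOH and a cinchona-derived N-benzyl quaternary ammonium chloride (the pseudoenantiomeric series that leads to the required oxirane) should attack only the chain-bearing double bond, since the methoxy-bearing one is deactivated, and give the epoxyquinone F4. Reduction with NaBH4/CeCl3·7H2O in MeOH at −78 °C should then take place at the C5 carbonyl from the face anti to the oxirane and give 13.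

**Step 5.** Facial discrimination may be poor because both flanks of the ketone are sp2 carbons and the catalyst sees only the iodine; the boron Lewis acid may also start to ionise the ketal. The fallback replaces asymmetric catalysis by resolution. It sets out from 9 and comes back at 10. Reduction with NaBH4/CeCl3·7H2O (MeOH, −78 °C) would give the racemic dienol F5. Acylation with Burkholderia cepacia lipase and vinyl acetate in tert-butyl methyl ether should, by the usual preference of this enzyme for the (R)-configured secondary alcohol, convert the unwanted enantiomer into the acetate F6 and leave 10.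

**Step 4.** Electrophilic iodine may add to the polyene or trigger its cyclisation, and the conjugate addition of pyridine may not discriminate fully between the two arms. The fallback moves the halogenation to the aromatic stage, where the phenol outcompetes the alkenes by a wide margin. It sets out from 7 and comes back at 9. Iodination with the morpholine–iodine complex (CH2Cl2, 0 °C) at the free ortho position para to the chain would give 5-farnesyl-2-iodo-4-methoxyphenol F7, and PhI(OAc)2 in MeOH would oxidise it directly to 9.

**Step 7.** The oxocarbenium ion at C2 may be trapped by the free C5 hydroxyl (transannular ketal), or the acid may open the oxirane with participation of that hydroxyl; harsher acid to force a slow hydrolysis would endanger the polyene. The fallback removes the free hydroxyl from the ionisation step. It sets out from 11 and comes back at 13, bypassing 12. Acetylation (Ac2O, pyridine, catalytic 4-dimethylaminopyridine) would give the acetate F8, hydrolysis on montmorillonite K10 in wet CH2Cl2 the β-iodo enone acetate F9, and NaOMe in MeOH at 0 °C would then exchange iodide for methoxide and cleave the acetate in one operation.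

**Step 8.** Methoxide may remove the C5 hydrogen (vinylogous enolisation) with β-elimination of the oxirane, or open the oxirane directly. The fallback moves the exchange to the acid side. It sets out from 12 and comes back at 13. Hydrolysis of the vinylogous acyl iodide in NaOAc/AcOH-buffered aqueous THF would give the cyclic 1,3-dione F10. Acid-catalysed enol ether formation (MeOH, catalytic camphorsulfonic acid, 3 Å molecular sieves, 0 °C) should place the methoxy group at the less hindered C4, because C2 is flanked by the quaternary C1.

## Further compounds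

F1 | step 6 | 1-bromo-2,4,5-trimethoxybenzene | COc1cc(OC)c(OC)cc1Br
F2 | step 6 | 1,2,4-trimethoxy-5-[(2E,6E)-3,7,11-trimethyldodeca-2,6,10-trien-1-yl]benzene | COc1cc(OC)c(OC)cc1C/C=C(\C)CC/C=C(\C)CCC=C(C)C
F3 | step 6 | 2-methoxy-5-[(2E,6E)-3,7,11-trimethyldodeca-2,6,10-trien-1-yl]cyclohexa-2,5-diene-1,4-dione | COC1=CC(=O)C(C/C=C(\C)CC/C=C(\C)CCC=C(C)C)=CC1=O
F4 | step 6 | (1R,6S)-4-methoxy-1-[(2E,6E)-3,7,11-trimethyldodeca-2,6,10-trien-1-yl]-7-oxabicyclo[4.1.0]hept-3-ene-2,5-dione | COC1=CC(=O)[C@]2(C/C=C(\C)CC/C=C(\C)CCC=C(C)C)O[C@@H]2C1=O
F5 | step 5 | racemic 2-iodo-4,4-dimethoxy-5-[(2E,6E)-3,7,11-trimethyldodeca-2,6,10-trien-1-yl]cyclohexa-2,5-dien-1-ol | IC1=CC(OC)(OC)C(C/C=C(\C)CC/C=C(\C)CCC=C(C)C)=CC1O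
F6 | step 5 | (1R)-2-iodo-4,4-dimethoxy-5-[(2E,6E)-3,7,11-trimethyldodeca-2,6,10-trien-1-yl]cyclohexa-2,5-dien-1-yl acetate | IC1=CC(OC)(OC)C(C/C=C(\C)CC/C=C(\C)CCC=C(C)C)=C[C@H]1OC(C)=O
F7 | step 4 | 2-iodo-4-methoxy-5-[(2E,6E)-3,7,11-trimethyldodeca-2,6,10-trien-1-yl]phenol | COc1cc(I)c(O)cc1C/C=C(\C)CC/C=C(\C)CCC=C(C)C
F8 | step 7 | (1R,2S,6R)-3-iodo-5,5-dimethoxy-6-[(2E,6E)-3,7,11-trimethyldodeca-2,6,10-trien-1-yl]-7-oxabicyclo[4.1.0]hept-3-en-2-yl acetate | IC1=CC(OC)(OC)[C@]2(C/C=C(\C)CC/C=C(\C)CCC=C(C)C)O[C@@H]2[C@@H]1OC(C)=O
F9 | step 7 | (1R,5S,6R)-4-iodo-2-oxo-1-[(2E,6E)-3,7,11-trimethyldodeca-2,6,10-trien-1-yl]-7-oxabicyclo[4.1.0]hept-3-en-5-yl acetate | IC1=CC(=O)[C@]2(C/C=C(\C)CC/C=C(\C)CCC=C(C)C)O[C@@H]2[C@@H]1OC(C)=O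
F10 | step 8 | (1R,5S,6R)-5-hydroxy-1-[(2E,6E)-3,7,11-trimethyldodeca-2,6,10-trien-1-yl]-7-oxabicyclo[4.1.0]heptane-2,4-dione | O=C1CC(=O)[C@]2(C/C=C(\C)CC/C=C(\C)CCC=C(C)C)O[C@@H]2[C@@H]1O
A1 | alternative 1 | 4,4,5-trimethoxy-2-[(2E,6E)-3,7,11-trimethyldodeca-2,6,10-trien-1-yl]cyclohexa-2,5-dien-1-one | COC1=CC(=O)C(C/C=C(\C)CC/C=C(\C)CCC=C(C)C)=CC1(OC)OC
A2 | alternative 1 | (1R,6S)-4,5,5-trimethoxy-1-[(2E,6E)-3,7,11-trimethyldodeca-2,6,10-trien-1-yl]-7-oxabicyclo[4.1.0]hept-3-en-2-one | COC1=CC(=O)[C@]2(C/C=C(\C)CC/C=C(\C)CCC=C(C)C)O[C@@H]2C1(OC)OC
A3 | alternative 2 | (1S,2S)-3-bromocyclohexa-3,5-diene-1,2-diol | O[C@H]1C=CC=C(Br)[C@H]1O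
A4 | alternative 3 | 5-methoxy-2-[(2E,6E)-3,7,11-trimethyldodeca-2,6,10-trien-1-yl]phenol | COc1ccc(C/C=C(\C)CC/C=C(\C)CCC=C(C)C)c(O)c1
A5 | alternative 3 | (6R)-6-hydroxy-3-methoxy-6-[(2E,6E)-3,7,11-trimethyldodeca-2,6,10-trien-1-yl]cyclohexa-2,4-dien-1-one | COC1=CC(=O)[C@@](O)(C/C=C(\C)CC/C=C(\C)CCC=C(C)C)C=C1
A6 | alternative 3 | (1R,5R,6R)-5-hydroxy-4-methoxy-1-[(2E,6E)-3,7,11-trimethyldodeca-2,6,10-trien-1-yl]-7-oxabicyclo[4.1.0]hept-3-en-2-one | COC1=CC(=O)[C@]2(C/C=C(\C)CC/C=C(\C)CCC=C(C)C)O[C@@H]2[C@H]1O
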